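Percent of charge is what stays put. Thursday's flask, charged with twice the substrate of Saturday's, holds 91.5% of its substrate at 3.00 h against 91.7%, the same within scatter. So I take the loss of substrate as first-order and watch the logarithm of its percent: Saturday's last reading gives a slope of 0.0293 h⁻¹.

| setting | Saturday's | Thursday's | flask |
|---|---|---|---|
| substrate | 11 mM | 22 mM | 11 mM |
| first nucleophile | 14.3 mM | 14.3 mM | 14.3 mM |
| second nucleophile | 8.8 mM | 8.8 mM | 8.80 mM |
| remark | the very flask that is asked about, followed so far | run made earlier |  |
| time |  |  | 12 h |

| run | time / h | target / % | substrate / % |
|---|---|---|---|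
| Saturday's | 3.00 | 5.9 | 91.7 |
| Saturday's | 4.00 | 6.9 | 89.8 |
| Saturday's | 5.00 | 8.3 | 86.2 |
| Saturday's | 6.00 | 8.6 | 83.9 |
| Thursday's | 3.00 | 5.3 | 91.5 |
| Thursday's | 4.00 | 5.9 | 89.2 |
| Thursday's | 5.00 | 8.1 | 87.2 |

(scatter of a reading: 0.5 percentage points)

Single ratios of target to substrate lost wobble, so I sum over the readings. Saturday's flask gives a capture share, target gained per substrate lost, of 0.614, and Thursday's gives 0.601. The two flasks run together because first nucleophile stays near its charge: counting one per target, Thursday's flask, with more substrate than first nucleophile, has spent 12.5% of it by 5.00 h. It is the limiting reagent in name, and that does not show yet.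

- the moment within 12 h at which there is most target
- the amount of target, in percent of the substrate charged, at that time
- the first time at which target reaches 5.2%, in the same percent

For Saturday's flask I hold the share and the slope. Substrate keeps falling, so target keeps rising, and I put the most at 12 h, with 18.2%. The level is reached at 3.03 h. The forecast also says 12 h, but with 11.5%, below mine, and 2.8 h, holding that “target is probably still creeping up”.

The simulation gives 12.0 h, 17.3% and 3.16 h.

    intermediate → solvolysis product (k = 0.200 min⁻¹)
    first nucleophile + intermediate → target (k = 28.0 L mol⁻¹ min⁻¹)
    second nucleophile + intermediate → other capture product (k = 5.20 L mol⁻¹ min⁻¹)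
    substrate → intermediate (k = 4.70 × 10⁻⁴ min⁻¹)

Throughout, substrate fed intermediate with a half-life of 25 h, the rate-limiting step, while intermediate slid from 0.0710% at 1.20 h to 0.0567% at 12.0 h, made about as fast as used (ratio 0.999 at 12.0 h). Intermediate passed on to target while first nucleophile fell to 87% of its charge, and also to solvolysis product and other capture product, which stood at 9.27% and 2.09% at 12.0 h; target's share of the substrate lost by then is 0.602.

For the same flask left until 50 h, share and slope give 47.2% of target. The simulation gives 43.4%, lower than that.

The earlier runs and the new flask were computed for substances that don't exist; scatter was added.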